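What is left of your starting material is to go into the dusk run, which holds more free catalyst than any earlier flask, and you want to know what it will give.

| flask | starting material | free catalyst | time |
|---|---|---|---|
| midnight | 0.500 M | 0.0400 M |  |
| dawn | 0.200 M | 0.0400 M |  |
| winter | 0.500 M | 0.0800 M |  |
| dusk | 0.170 M | 0.120 M | 41 min |

- midnight run (time / min: [product] / M): 1.6: 0.011; 2.8: 0.017; 4.8: 0.026; 8.2: 0.031; 14: 0.065; 24: 0.118; 41: 0.228
- dawn run (time / min: [product] / M): 1.6: 0.004; 2.8: 0.001; 4.8: 0.010; 8.2: 0.005; 14: 0.010; 24: 0.011; 41: 0.025
- winter run (time / min: [product] / M): 1.6: 0.018; 2.8: 0.022; 4.8: 0.035; 8.2: 0.074; 14: 0.111; 24: 0.184; 41: 0.296

(each reading ± 0.005 M)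

- apparent order in [free catalyst] of the starting rate, round the charge of the midnight run (the rate where two percent of its starting material have turned into product)
- apparent order in [starting material] of the starting rate, round the charge of the midnight run (the rate where two percent of its starting material have turned into product) (one fixed amount of product, the same in the runs compared)
- the dawn run starts with 0.300 M less of starting material than the midnight run, and with no product. Compared where both hold the same amount of starting material, once fifteen percent of what the dawn run was charged with has turned into product, is the dawn run faster, slower or alike (within a tenth)?
- product in the dusk run at 41 min, as a share of the starting material charged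

- Overall: starting material -> product, with free catalyst as catalyst.
- Constant volume, constant temperature.
- Bound and free are read together.
- An order is taken over about fifteen percent of the charge, up and down.

Start from the dawn run, the nearest flask, and ask which numbers must be known well to carry its reading of 0.025 M at 41 min over to dusk. The order in starting material enters twice. The ratio of the dusk charge to the dawn charge is 0.850, so an order off by 0.5 moves that step by a factor 0.922; the ratio of the dawn charge to the midnight charge is 0.400, and the same error moves whatever is carried from midnight to dawn by a factor 0.632. I read the order from the mean rates, 0.00464 M/min for midnight over 14 min and 6.10 × 10⁻⁴ M/min for dawn over 41 min, which gives 2.22 and a dusk factor of 0.698. The scatter of the dawn reading shifts the outcome by about 2.05% of the charge.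

Next comes the catalyst, which the dusk run holds at 3.00 times the dawn charge. Take as the zero of the scale a flask where product goes in proportion to catalyst: winter would read 0.456 M, and dusk would reach 30.8%. But winter reads 0.296 M against 0.228 M for midnight. The gain per added catalyst reads 1.70; call this the dose, the product that a unit of catalyst adds by 41 min at a charge of 0.500 M, a turnover number of sorts.

Scaled by the order, the dose explains 0.00893 M of the dawn reading, leaving 0.0161 M. I assume that the dose part grows with catalyst and the remainder does not. For dusk the dose part becomes 0.0187 M, and the total 0.0299 M, which is 17.6% of the charge. With an order lower by 0.5 the same reckoning gives 23.7%, so the order has to be known well too.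

The forecast gave orders of 0.7 in catalyst and 2.2 in starting material, dawn slower, and 19% for dusk, on the ground “Winter shows the same effect, so product activates”.

The flask gives orders of 0.95 and 1.7, a dawn run at 0.091 of the midnight rate, so slower, and 20.2% for dusk, 2.7 percentage points above my figure.

    free catalyst + starting material ⇌ catalyst-substrate complex, settled at all times (1.670 /M)
    catalyst-substrate complex + starting material ⇌ doubly bound catalyst, settled at all times (0.2880 /M)
    doubly bound catalyst → product + catalyst-substrate complex (2.226 /min)
    starting material + product → 2 product (0.1068 /M/min)
    free catalyst → spent catalyst (0.1260 /min)

Of the 0.0344 M of product in the dusk run, the dose part reckoned above comes to 54.3%; in the midnight run the dose times the charge of free catalyst comes to 29.8% of the reading at 41 min. The path from free catalyst to spent catalyst holds the dusk run down. The dusk run without this path reaches 42.9% in place of 20.2%.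

Readings and results are simulated with constants of no real substance; scatter was added.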